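- Hours did not order the earlier runs: Thursday's flask took 4.00 h to give 17.8% of Z, while Saturday's, with twice the G, took 2.00 h to give 17.3%.

| setting | Thursday's | Friday's | Saturday's | Monday's | birch | alder | elm | maple |
|---|---|---|---|---|---|---|---|---|
| L | 0.050 M | 0.050 M | 0.050 M | 0.025 M | 0.050 M | 0.050 M | 0.050 M | 0.050 M |
| G | 4 equiv | 2 equiv | 8 equiv | 4 equiv | 4.00 equiv | 4.00 equiv | 4.00 equiv (fed, over 2.00 h) | 4.00 equiv |
| remark | run made earlier | run made earlier | run made earlier | run made earlier | one stirred flow tank at steady state, fed with the mixture as stated, mean residence time 4.0 h | one stirred flow tank at steady state, fed with the mixture as stated, mean residence time 12.0 h | all but G at the start; G goes in evenly over 2.00 h, the run ends at 4.0 h | everything together in a closed stirred flask, run for 4.0 h |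
| time |  |  |  |  |  |  | 4.0 h | 4.0 h |

- Thursday's (time / h: Z / %): 0.333: 0.5; 0.500: 0.9; 0.833: 0.8; 1.33: 3.4; 2.50: 9.4; 4.00: 17.8
- Friday's (time / h: Z / %): 0.250: 0.5; 0.417: 0; 0.667: 0.1; 1.33: 1.4; 2.00: 1.7; 3.00: 4.5
- Saturday's (time / h: Z / %): 0.500: 0.9; 1.00: 6.4; 1.50: 10.3; 2.00: 17.3; 2.50: 23.2; 3.00: 27.8
- Monday's (time / h: Z / %): 0.250: 0; 0.833: 0.9; 1.33: 0.6; 2.50: 4.3; 3.00: 5.5

(scatter of a reading: 0.5 percentage points)

- the stated concentrations are those of everything mixed, before any reaction; amounts are the same in each set-up
- the feed brings no volume worth counting
- the earlier runs were made in a closed, stirred flask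

- the set-up with the highest amount of Z at the outlet or at the end, in percent of the L put in ("none" if the first two lie within 2 percentage points) (birch / alder / elm / maple / none)
- amount of Z at the outlet or at the end, in percent of the L put in, birch
- amount of Z at the outlet or at the end, in percent of the L put in, alder
- amount of Z at the outlet or at the end, in percent of the L put in, elm
- amount of Z at the outlet or at the end, in percent of the L put in, maple

- Both of those flasks held the same product of charged c_G and hours, 48.0 M·min. I called this product the exposure. I divided the rate of Z by the rate at which exposure grows, which is c_G, and read Z as a curve in exposure; I used that curve as an approximation, not as a law, for the readings did not show that every step uses G.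
- Maple repeats Thursday's recipe, so I took 17.8%.
- In elm, G enters evenly, so I counted 3.00 h at full c_G, an exposure of 36.0 M·min. Between Thursday's last two readings that gave 12.2%. Saturday's 1.50 h reading, at that exposure, shows 10.3%, which is 1.9 percentage points under Thursday's curve, so the curve is rough, but I kept Thursday's, since elm ends at Thursday's c_G.
- My first tank estimate used the mean residence time, which put birch at maple's exposure. That was the weak link: a tank's outlet mixes ages (the residence-time distribution).
- So I reforged it. Thursday's line rises by 0.0560 h⁻¹ as a fraction of the L charged and starts at 0.821 h. Saturday's last exposure equals 6.00 h at c_G as charged here, and beyond that age, for want of readings, I held Z flat. Averaged over ages, this gave birch 13.2% and alder 22.0%. Alder's figure is soft, since 60.7% of its outlet is older than that age.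
- The forecast named alder, as I did, and gave birch 15%, alder 35%, elm 12% and maple 17.6%, reasoning “so both steps look first order in G”. Its alder stood above mine.
- The flasks gave birch 14.2%, alder 27.4%, elm 12.3% and maple 17.9%, so alder came highest, 7.6 points under the forecast.

    L + G → X (k = 8.30 × 10⁻⁴ M⁻¹ s⁻¹)
    G + X → J (k = 4.90 × 10⁻⁴ M⁻¹ s⁻¹)
    J → Z (k = 3.00 × 10⁻⁴ s⁻¹)
    J → Q (k = 8.50 × 10⁻⁵ s⁻¹)
    J → D (k = 2.50 × 10⁻⁴ s⁻¹)
    Q ⇌ E (K = 0.170, k = 1.40 × 10⁻⁴ s⁻¹)

- Left for 40.0 h, maple reached Z 47.2% with D 39.3%. Maple's exposure of 48.0 M·min gave 17.9%, beside Saturday's 17.3% at that exposure. The neighbouring flask, maple's with 2.40 equiv of G, ran at 0.600 of maple's exposure, close to the 0.625 of Thursday's 2.50 h reading of 9.4%, and that neighbouring flask gave 8.70%.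

Readings and results come from a simulation with made-up constants; the scatter is artificial.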